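If these flasks end within 1.5 percentage points of one another, the way of adding is not worth a choice, so what has to be reckoned is what the adding costs in time.

| setting | beta | epsilon | alpha | delta | elm | maple | alder | oak |
|---|---|---|---|---|---|---|---|---|
| substrate | 0.40 M | 0.56 M | 0.88 M | 0.40 M | 0.40 M (fed, over 15 min) | 0.40 M | 0.40 M | 0.40 M |
| partner | 0.40 M | 0.40 M | 0.40 M | 0.80 M | 0.400 M | 0.400 M | 0.400 M (in portions, 2, over 15 min) | 0.400 M (fed, over 15 min) |
| remark | run made earlier | run made earlier | run made earlier | run made earlier | all else is in the flask from the start; the feed brings no volume worth counting | everything together at the start | first portion at the start, last at 15 min | all else is in the flask from the start; the feed brings no volume worth counting |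
| time |  |  |  |  | 80 min | 80 min | 80 min | 80 min |

| run | time / min | mono adduct / % | substrate / % |
|---|---|---|---|
| beta | 12.0 | 18.4 | 66.5 |
| beta | 25.0 | 30.8 | 43.9 |
| beta | 40.0 | 34.6 | 31.6 |
| beta | 50.0 | 38.5 | 27.1 |
| epsilon | 5.00 | 7.7 | 82.9 |
| epsilon | 12.0 | 16.2 | 66.3 |
| epsilon | 30.0 | 30.0 | 41.9 |
| epsilon | 60.0 | 39.0 | 23.5 |
| alpha | 5.00 | 9.2 | 82.7 |
| alpha | 12.0 | 17.5 | 68.4 |
| alpha | 30.0 | 27.9 | 47.0 |
| alpha | 60.0 | 34.3 | 32.1 |
| delta | 5.00 | 15.9 | 67.2 |
| delta | 12.0 | 28.4 | 42.3 |
| delta | 30.0 | 43.9 | 18.9 |
| delta | 60.0 | 45.6 | 11.1 |

(each reading ± 1 percentage point)

1. which flask leads in amount of mono adduct, in percent of the substrate charged ("all alike" within 1.5 percentage points) (elm / maple / alder / oak / all alike)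
2. how much mono adduct is there at the end, in percent of the substrate charged: elm
3. how much mono adduct is there at the end, in percent of the substrate charged: maple
4. how much mono adduct is there at the end, in percent of the substrate charged: alder
5. how much mono adduct is there at the end, in percent of the substrate charged: oak

- a reading or a percentage of mono adduct counts all its forms, free or not
- a reading of substrate is of its free form alone

The beta run has maple's charges. Its first reading, 18.4% mono adduct at 12.0 min, taken with the mean c(partner) and mean c(substrate) over that stretch, reads as a rate constant of 0.0507 L mol⁻¹ min⁻¹. In beta's last reading, twice the mono adduct plus the free substrate comes to 104%, so free substrate is taken to fall by two for each mono adduct, which makes it the limiting reagent. The lifetime of partner against substrate as charged is then 49.3 min, and the dosing count, the number of such lifetimes that the addition lasts, is 0.304.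

This reckoning integrates that rate and puts maple at 44.5%. The gap between maple and a dosed flask has a bound from below of zero, for a feed of no length. Its bound from above comes from letting the whole dose wait for the end of the feed, which reads maple's curve at 65.0 min: 42.3%, a gap of 2.2 points. To tighten it, note that a steady feed and two equal portions both arrive on average after 7.50 min, half the feed time. That gives 43.5% and a gap of 1 point, smaller than the margin.

The forecast says all alike, because each dosing mode “lands at the same state”: elm 42.5%, maple 43.5%, alder 42.5%, oak 42.5%. Its maple stands lower than this reckoning's, and its gap of 1 point lies inside the bracket.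

The flasks come out all alike: maple 43.0%, elm 42.2%, alder 42.2%, oak 42.3%. The gap of 0.80 points lies inside the bracket. At 15.0 min the mono adduct stands at 12.0% in elm, 11.8% in alder and 12.2% in oak.

    substrate + partner → mono adduct (k = 0.0514 L mol⁻¹ min⁻¹)
    partner + mono adduct → double product (k = 0.0609 L mol⁻¹ min⁻¹)
    substrate + mono adduct ⇌ idle adduct, settled at all times (K = 72.1 L mol⁻¹)

Elm dosed over 1.50 min has a dosing count of 0.0304, and that flask ends at 43.0%.

All runs were computed with constants of no real substance.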